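**Strategy.** The cyclobutane is cut at its C1–C2 bond, between quaternary C1 (CH3, CO2R) and the guaiacyl-bearing C2–H. Both carbons are radical-stabilising and are the termini of a vanillin/alanine azomethine ylide, so a nitrogen is placed between them: the precursor is a 5-aryl-2-methylpyrrolidine-2,4-dicarboxylate from a silver-catalysed asymmetric [3+2] cycloaddition and C5 epimerisation. Nitrogen deletion (1,1-diazene, loss of N2, 1,4-biradical coupling) contracts this ring to the fully substituted cyclobutane with all four stereocentres in place. Its three differentiated esters (tert-butyl, benzyl, methyl) are then unmasked one at a time and each acid is joined to the C6-epimeric bicyclic amino alcohol by an inverting Mitsunobu reaction.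

Key step: step 7

Remark 1: the amino alcohol unit is built exactly as written in the target SMILES (cis-fused, C4 and C7 methyls on the face of the ring-fusion hydrogens, C6 oxygen on the opposite face).
Remark 2: the QUINAP enantiomer (step 5) is defined as the one that gives cycloadduct 11. The sense of induction of the TaniaPhos enantiomer (step 11) is assigned by analogy; the antipodal ligand is used if the sense proves opposite.
Remark 3: from compound 14 onwards the cyclobutane keeps the numbering of 14 (C1 quaternary with CH3 and carboxyl, C2 aryl, C3 carboxyl, C4 side chain; ring configuration 1R,2S,3S,4S throughout), and "group Q" means the (4R,4aR,6R,7R,7aS)-2,4,7-trimethyloctahydro-1H-cyclopenta[c]pyridin-6-yl ester group.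

Step 1
Reactants: 1 tert-butyl but-2-ynoate; 2 but-3-en-1-ylmagnesium bromide
Product: 4 tert-butyl (2E)-3-methylhepta-2,6-dienoate, via alkenylcopper adduct 3 (not isolated)
Conditions: 2 and CuBr·SMe2 (1.2 equiv each), THF, −40 °C; 1, −78 °C; MeOH, −78 °C
Reagents that add atoms: none
Why: Syn carbocupration of the alkynoate by the butenylcopper reagent and cold, stereoretentive protonation of the alkenylcopper place the butenyl chain trans to the ester, which fixes the (E) trisubstituted enoate of the later side chain (organocopper conjugate addition to an ynoate).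

Step 2
Reactants: 4 tert-butyl (2E)-3-methylhepta-2,6-dienoate; 5 methyl acrylate
Product: 6 1-tert-butyl 8-methyl (2E,6E)-3-methylocta-2,6-dienedioate
Conditions: 5 (5 equiv), second-generation Hoveyda–Grubbs catalyst (3 mol %), CH2Cl2, 40 °C
Reagents that add atoms: none
Why: Olefin cross-metathesis of the terminal alkene with the acrylate should give the (E)-disubstituted enoate under thermodynamic control, while the trisubstituted electron-poor C2=C3 alkene is inert to the catalyst.

Step 3
Reactants: 7 vanillin
Product: 8 3-methoxy-4-[(triisopropylsilyl)oxy]benzaldehyde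
Conditions: TIPSCl, imidazole, DMF, rt
Reagents that add atoms: triisopropylsilyl chloride, CC(C)[Si](Cl)(C(C)C)C(C)C
Why: Silylation masks the oxidation-prone and Mitsunobu-active phenol with a group that tolerates acid and is removed by fluoride at the end (silyl ether formation).

Step 4
Reactants: 8 3-methoxy-4-[(triisopropylsilyl)oxy]benzaldehyde; 9 L-alanine benzyl ester hydrochloride
Product: 10 benzyl (2S)-2-{[(E)-{3-methoxy-4-[(triisopropylsilyl)oxy]phenyl}methylidene]amino}propanoate
Conditions: Et3N, MgSO4, CH2Cl2, rt; used crude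
Reagents that add atoms: none
Why: Dehydrating condensation gives the (E)-aldimine that serves as azomethine ylide precursor; the alanine stereocentre is erased in the next step, so its configuration is immaterial (imine formation).

Step 5
Reactants: 10 the aldimine; 6 1-tert-butyl 8-methyl (2E,6E)-3-methylocta-2,6-dienedioate
Product: 11 2-benzyl 4-methyl (2S,3S,4S,5R)-3-[(3E)-5-tert-butoxy-3-methyl-5-oxopent-3-en-1-yl]-5-{3-methoxy-4-[(triisopropylsilyl)oxy]phenyl}-2-methylpyrrolidine-2,4-dicarboxylate (2-ester, 4-ester and 5-aryl all cis; 3-alkyl trans to them)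
Conditions: AgOAc (5 mol %), QUINAP (5.5 mol %, one enantiomer, per remark 2), i-Pr2NEt (10 mol %), THF, −20 °C
Reagents that add atoms: none
Why: Silver-catalysed asymmetric [3+2] cycloaddition of the N,O-chelated azomethine ylide to the disubstituted methyl enoate only (the β,β-disubstituted tert-butyl enoate is too hindered) in the endo mode: the chelated ylide geometry sets 2-ester/5-aryl cis, endo approach sets the 4-ester cis to both, the (E)-alkene sets 3-alkyl trans to the 4-ester, and the chiral silver complex selects the ylide face.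

Step 6
Reactants: 11 the endo cycloadduct
Product: 12 2-benzyl 4-methyl (2S,3S,4S,5S)-3-[(3E)-5-tert-butoxy-3-methyl-5-oxopent-3-en-1-yl]-5-{3-methoxy-4-[(triisopropylsilyl)oxy]phenyl}-2-methylpyrrolidine-2,4-dicarboxylate (5-aryl trans to both ring esters, cis to the 2-methyl)
Conditions: [Ir{dF(CF3)ppy}2(dtbpy)]PF6 (1 mol %), PhSH (1 equiv), MeOH, blue LEDs, rt
Reagents that add atoms: none
Why: Reversible hydrogen-atom abstraction of the benzylic α-amino C5–H by the photogenerated thiyl radical and H-atom return from the thiol equilibrate C5 alone (C2 is quaternary, the other ring C–H bonds are polarity-mismatched, and the molecule holds no terminal alkene for thiol–ene addition), and the equilibrium should favour 12 because the aryl group escapes the cis relationship to the adjacent C4 ester (light-mediated thiyl-radical epimerisation of amines).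

Step 7
Reactants: 12 the 5S pyrrolidine
Product: 14 1-benzyl 3-methyl (1R,2S,3S,4S)-4-[(3E)-5-tert-butoxy-3-methyl-5-oxopent-3-en-1-yl]-2-{3-methoxy-4-[(triisopropylsilyl)oxy]phenyl}-1-methylcyclobutane-1,3-dicarboxylate, via 1,1-diazene 13 (not isolated)
Conditions: PhI(OH)OTs (2.5 equiv), H2NCO2NH4 (8 equiv), CF3CH2OH, 80 °C
Reagents that add atoms: none
Why: The hypervalent iodine reagent and ammonia (from ammonium carbamate) generate an electrophilic iodonitrene that aminates the ring nitrogen of 12 to 1,1-diazene 13, which extrudes N2 to a singlet 1,4-biradical (benzylic at the aryl-bearing carbon, tertiary and ester-stabilised at the methyl-bearing carbon) whose radical–radical coupling forms the bond between these two carbons. The closest known reaction type is the iodonitrene-mediated contraction of polysubstituted pyrrolidines to cyclobutanes (nitrogen deletion through a 1,1-diazene). The cyclobutane is the only ring closed, by intramolecular recombination of the 1,4-biradical, that is a ring contraction from five to four members with loss of the former ring nitrogen. No stereocentre is created from scratch: the two carbons that become bonded keep their configuration because collapse of the singlet biradical is faster than rotation about its C–C bonds, so the 2S,5S arrangement of 12 (aryl cis to the C2 methyl, trans to both ring esters) is transcribed into 14, and the two bystander centres are not touched. The step needs coupling to outrun β-scission of the biradical into two alkenes and needs the oxidant to attack nitrogen and not the arene; the alternating trans arrangement of the large groups lets the four-membered ring close without eclipsing them, the secondary NH is the only nucleophilic nitrogen (no tertiary amine is present yet), the three alkyl esters are inert, and the silyl ether (not a free phenol) with the ammonia buffer protects the electron-rich ring.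

Step 8
Reactants: 14 the cyclobutane triester
Product: 15 side-chain acid: compound 14 with the tert-butyl ester cleaved to the free (E)-3-methylpent-2-enoic acid terminus (C1 benzyl ester, C3 methyl ester and aryl silyl ether retained)
Conditions: TFA/CH2Cl2 (1:3), 0 °C to rt
Reagents that add atoms: none
Why: Acidolysis removes only the tert-butyl ester through the tert-butyl cation without base, so the epimerisable C3–H is safe and the benzyl ester, methyl ester and acid-stable aryl silyl ether stay on (tert-butyl ester cleavage).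

Step 9
Reactants: 16 but-2-yn-1-amine hydrochloride
Product: 17 tert-butyl but-2-yn-1-ylcarbamate
Conditions: Boc2O, Et3N, CH2Cl2, 0 °C to rt
Reagents that add atoms: di-tert-butyl dicarbonate, CC(C)(C)OC(=O)OC(=O)OC(C)(C)C
Why: Carbamate formation installs a nitrogen substituent that tolerates the Grignard and cobalt steps and is itself the latent N-methyl group (N-acylation).

Step 10
Reactants: 17 tert-butyl but-2-yn-1-ylcarbamate; 18 (E)-1,4-dibromobut-2-ene
Product: 19 tert-butyl [(2E)-4-bromobut-2-en-1-yl](but-2-yn-1-yl)carbamate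
Conditions: NaH, DMF, 0 °C; 18 (3 equiv), 0 °C to rt
Reagents that add atoms: none
Why: SN2 alkylation of the carbamate anion with an excess of the symmetrical dibromide should stop at monosubstitution and leaves the allylic bromide needed for the next step (N-alkylation).

Step 11
Reactants: 19 the allylic bromide
Product: 20 tert-butyl (but-2-yn-1-yl)[(2R)-2-methylbut-3-en-1-yl]carbamate
Conditions: MeMgBr (1.5 equiv), CuBr·SMe2 (5 mol %), TaniaPhos (6 mol %, the enantiomer that gives 20, see remark 2), CH2Cl2, −78 °C
Reagents that add atoms: methylmagnesium bromide, C[Mg]Br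
Why: Copper-catalysed asymmetric allylic alkylation delivers the methyl group in SN2′ fashion to the carbon next to the CH2N group, and the chiral ferrocenyl diphosphine complex selects the alkene face to give the branched 2R product that becomes C4 of the bicycle.

Step 12
Reactants: 20 the 1,7-enyne
Product: 21 tert-butyl (4R,4aR)-4,7-dimethyl-6-oxo-1,3,4,4a,5,6-hexahydro-2H-cyclopenta[c]pyridine-2-carboxylate
Conditions: Co2(CO)8 (10 mol %), tetramethylthiourea (60 mol %), CO (1 atm), benzene, 70 °C
Reagents that add atoms: carbon monoxide, [C-]#[O+]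
Why: Intramolecular Pauson–Khand [2+2+1] reaction builds the cyclopentenone and the piperidine ring at once with the alkyne methyl α to the ketone, and the C4 methyl should sit pseudo-equatorial in the chair-like cobaltacycle-forming transition state so that C4a–H forms cis to it.

Step 13
Reactants: 21 the bicyclic enone
Product: 23 tert-butyl (4R,4aR,7R,7aS)-4,7-dimethyl-6-oxooctahydro-2H-cyclopenta[c]pyridine-2-carboxylate, via C7-epimeric cis-ketone 22 (not isolated)
Conditions: H2 (1 atm), Pd/C, EtOAc, rt; filter; DBU, CH2Cl2, rt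
Reagents that add atoms: none
Why: Hydrogen adds to the tetrasubstituted enone from the face of the C4a hydrogen to give the cis ring fusion, and base then epimerises the ketone α-carbon C7 to the more stable isomer with the methyl trans to the C7a–C1 bond (heterogeneous hydrogenation, then thermodynamic enolisation).

Step 14
Reactants: 23 the saturated ketone
Product: 24 tert-butyl (4R,4aR,6S,7R,7aS)-6-hydroxy-4,7-dimethyloctahydro-2H-cyclopenta[c]pyridine-2-carboxylate
Conditions: LiBH(s-Bu)3 (L-Selectride), THF, −78 °C; NaOH, H2O2, 0 °C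
Reagents that add atoms: none
Why: The bulky hydride attacks the cyclopentanone anti to the adjacent C7 methyl and gives the 6S alcohol (OH cis to that methyl), deliberately the epimer of the ester configuration because each later esterification inverts C6 (substrate-controlled ketone reduction).

Step 15
Reactants: 24 the Boc-protected alcohol
Product: 25 (4R,4aR,6S,7R,7aS)-2,4,7-trimethyloctahydro-1H-cyclopenta[c]pyridin-6-ol
Conditions: LiAlH4, THF, reflux
Reagents that add atoms: none
Why: LiAlH4 reduces the tert-butyl carbamate to the N-methyl group while the secondary alkoxide is untouched, so no stereocentre changes (carbamate reduction).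

Step 16
Reactants: 15 the side-chain acid; 25 the 6S amino alcohol
Product: 26 side-chain mono(Q) ester: 1-benzyl 3-methyl (1R,2S,3S,4S)-2-{3-methoxy-4-[(triisopropylsilyl)oxy]phenyl}-1-methyl-4-[(3E)-3-methyl-5-oxo-5-{[(4R,4aR,6R,7R,7aS)-2,4,7-trimethyloctahydro-1H-cyclopenta[c]pyridin-6-yl]oxy}pent-3-en-1-yl]cyclobutane-1,3-dicarboxylate
Conditions: 25 (1.3 equiv), PPh3 (1.6 equiv), DIAD (1.6 equiv), THF, 0 °C to rt
Reagents that add atoms: none
Why: In the Mitsunobu esterification the enoate carboxylate displaces the oxyphosphonium-activated alcohol by SN2 with inversion (6S to 6R), the only free acid being the side-chain one and the silyl ether keeping the phenol from acting as a competing pronucleophile.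

Step 17
Reactants: 26 the side-chain mono(Q) ester
Product: 28 C1 carboxylic acid: compound 26 with the benzyl ester at quaternary C1 cleaved to CO2H (C3 methyl ester, side-chain Q ester and aryl silyl ether retained), via triethylsilyl ester 27 (not isolated)
Conditions: Pd(OAc)2 (10 mol %), Et3SiH (3 equiv), Et3N (0.5 equiv), CH2Cl2, rt; MeOH, rt
Reagents that add atoms: none
Why: Palladium-catalysed silane transfer hydrogenolysis cleaves the benzyl–oxygen bond to the silyl ester and toluene without gaseous hydrogen, which should spare the hindered trisubstituted enoate, the other esters and the tertiary amine, and methanol then frees the acid (chemoselective benzyl ester hydrogenolysis).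

Step 18
Reactants: 28 the C1 carboxylic acid; 25 the 6S amino alcohol
Product: 29 bis(Q) ester: cyclobutane with the side-chain carboxyl and the C1 carboxyl both esterified by group Q, C3 methyl ester and aryl silyl ether retained
Conditions: 25 (1.5 equiv), PPh3 (2 equiv), DIAD (2 equiv), THF, 0 °C to rt
Reagents that add atoms: none
Why: Mitsunobu esterification makes the hindered quaternary carboxylate the nucleophile and the alcohol the electrophile, so no acyl transfer at the congested C1 carbonyl is needed and C6 of the alcohol is inverted to 6R (SN2 at the oxyphosphonium salt).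

Step 19
Reactants: 29 the bis(Q) ester
Product: 31 C3 carboxylic acid: compound 29 with the C3 methyl ester cleaved to CO2H (both Q esters and aryl silyl ether retained), via trimethylstannyl ester 30 (not isolated)
Conditions: Me3SnOH (6 equiv), toluene, 80 °C; 5% aq HCl, then pH 7 phosphate buffer
Reagents that add atoms: trimethyltin hydroxide, C[Sn](C)(C)O
Why: Trimethyltin hydroxide attacks only the sterically accessible methyl ester under near-neutral conditions, leaving the two esters of the hindered secondary alcohol (one conjugated, one at a quaternary carbon) intact and the C3–H, which already sits in its favoured trans,trans arrangement, unepimerised (mild organotin ester hydrolysis).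

Step 20
Reactants: 31 the C3 carboxylic acid; 25 the 6S amino alcohol
Product: 32 tris(Q) ester of the cyclobutane triacid with the aryl triisopropylsilyl ether retained (O-silyl ether of the target)
Conditions: 25 (1.5 equiv), PPh3 (2 equiv), DIAD (2 equiv), THF, 0 °C to rt
Reagents that add atoms: none
Why: The third Mitsunobu esterification joins the last carboxylate to the amino alcohol with inversion at C6 (6S to 6R) under neutral conditions that do not epimerise the C3–H α to the new ester.

Step 21
Reactants: 32 the silyl-protected triester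
Product: 33 the target, CNP0251577.2
Conditions: TBAF, AcOH, THF, 0 °C
Reagents that add atoms: none
Why: Fluoride cleaves the aryl silyl ether selectively, and the acetic acid buffer prevents ester cleavage and epimerisation α to the ring esters (desilylation).

**Compound list**

1 | tert-butyl but-2-ynoate | CC#CC(=O)OC(C)(C)C | starting material
2 | but-3-en-1-ylmagnesium bromide | C=CCC[Mg]Br | starting material
3 | alkenylcopper adduct, tert-butyl (2Z)-2-cuprio-3-methylhepta-2,6-dienoate | C=CCC/C(C)=C(\[Cu])C(=O)OC(C)(C)C | intermediate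
4 | tert-butyl (2E)-3-methylhepta-2,6-dienoate | C=CCC/C(C)=C/C(=O)OC(C)(C)C | intermediate
5 | methyl acrylate | C=CC(=O)OC | starting material
6 | 1-tert-butyl 8-methyl (2E,6E)-3-methylocta-2,6-dienedioate | COC(=O)/C=C/CC/C(C)=C/C(=O)OC(C)(C)C | intermediate
7 | vanillin | COc1cc(C=O)ccc1O | starting material
8 | 3-methoxy-4-[(triisopropylsilyl)oxy]benzaldehyde | COc1cc(C=O)ccc1O[Si](C(C)C)(C(C)C)C(C)C | intermediate
9 | L-alanine benzyl ester hydrochloride | C[C@H](N)C(=O)OCc1ccccc1.Cl | starting material
10 | benzyl (2S)-2-{[(E)-{3-methoxy-4-[(triisopropylsilyl)oxy]phenyl}methylidene]amino}propanoate | COc1cc(/C=N/[C@@H](C)C(=O)OCc2ccccc2)ccc1O[Si](C(C)C)(C(C)C)C(C)C | intermediate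
11 | 2-benzyl 4-methyl (2S,3S,4S,5R)-3-[(3E)-5-tert-butoxy-3-methyl-5-oxopent-3-en-1-yl]-5-{3-methoxy-4-[(triisopropylsilyl)oxy]phenyl}-2-methylpyrrolidine-2,4-dicarboxylate | COc1cc([C@H]2[C@@H](C(=O)OC)[C@H](CC/C(C)=C/C(=O)OC(C)(C)C)[C@@](N2)(C)C(=O)OCc3ccccc3)ccc1O[Si](C(C)C)(C(C)C)C(C)C | intermediate
12 | 2-benzyl 4-methyl (2S,3S,4S,5S)-3-[(3E)-5-tert-butoxy-3-methyl-5-oxopent-3-en-1-yl]-5-{3-methoxy-4-[(triisopropylsilyl)oxy]phenyl}-2-methylpyrrolidine-2,4-dicarboxylate | COc1cc([C@@H]2[C@@H](C(=O)OC)[C@H](CC/C(C)=C/C(=O)OC(C)(C)C)[C@@](N2)(C)C(=O)OCc3ccccc3)ccc1O[Si](C(C)C)(C(C)C)C(C)C | intermediate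
13 | 1,1-diazene (N-nitrene) of pyrrolidine 12 | COc1cc([C@@H]2[C@@H](C(=O)OC)[C@H](CC/C(C)=C/C(=O)OC(C)(C)C)[C@@]([N+]2=[N-])(C)C(=O)OCc3ccccc3)ccc1O[Si](C(C)C)(C(C)C)C(C)C | intermediate
14 | 1-benzyl 3-methyl (1R,2S,3S,4S)-4-[(3E)-5-tert-butoxy-3-methyl-5-oxopent-3-en-1-yl]-2-{3-methoxy-4-[(triisopropylsilyl)oxy]phenyl}-1-methylcyclobutane-1,3-dicarboxylate | COc1cc([C@@H]2[C@@H](C(=O)OC)[C@H](CC/C(C)=C/C(=O)OC(C)(C)C)[C@@]2(C)C(=O)OCc3ccccc3)ccc1O[Si](C(C)C)(C(C)C)C(C)C | intermediate
15 | side-chain acid: cyclobutane 14 with the tert-butyl ester replaced by the free (E)-enoic acid (C1 benzyl ester, C3 methyl ester, ring 1R,2S,3S,4S) | COc1cc([C@@H]2[C@@H](C(=O)OC)[C@H](CC/C(C)=C/C(=O)O)[C@@]2(C)C(=O)OCc3ccccc3)ccc1O[Si](C(C)C)(C(C)C)C(C)C | intermediate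
16 | but-2-yn-1-amine hydrochloride | CC#CCN.Cl | starting material
17 | tert-butyl but-2-yn-1-ylcarbamate | CC#CCNC(=O)OC(C)(C)C | intermediate
18 | (E)-1,4-dibromobut-2-ene | BrC/C=C/CBr | starting material
19 | tert-butyl [(2E)-4-bromobut-2-en-1-yl](but-2-yn-1-yl)carbamate | CC#CCN(C/C=C/CBr)C(=O)OC(C)(C)C | intermediate
20 | tert-butyl (but-2-yn-1-yl)[(2R)-2-methylbut-3-en-1-yl]carbamate | CC#CCN(C[C@@H](C=C)C)C(=O)OC(C)(C)C | intermediate
21 | tert-butyl (4R,4aR)-4,7-dimethyl-6-oxo-1,3,4,4a,5,6-hexahydro-2H-cyclopenta[c]pyridine-2-carboxylate | O=C1C[C@H]2C(CN(C(=O)OC(C)(C)C)C[C@@H]2C)=C1C | intermediate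
22 | tert-butyl (4R,4aR,7S,7aS)-4,7-dimethyl-6-oxooctahydro-2H-cyclopenta[c]pyridine-2-carboxylate | O=C1C[C@H]2[C@H](CN(C(=O)OC(C)(C)C)C[C@@H]2C)[C@@H]1C | intermediate
23 | tert-butyl (4R,4aR,7R,7aS)-4,7-dimethyl-6-oxooctahydro-2H-cyclopenta[c]pyridine-2-carboxylate | O=C1C[C@H]2[C@H](CN(C(=O)OC(C)(C)C)C[C@@H]2C)[C@H]1C | intermediate
24 | tert-butyl (4R,4aR,6S,7R,7aS)-6-hydroxy-4,7-dimethyloctahydro-2H-cyclopenta[c]pyridine-2-carboxylate | O[C@H]1C[C@H]2[C@H](CN(C(=O)OC(C)(C)C)C[C@@H]2C)[C@H]1C | intermediate
25 | (4R,4aR,6S,7R,7aS)-2,4,7-trimethyloctahydro-1H-cyclopenta[c]pyridin-6-ol | O[C@H]1C[C@H]2[C@H](CN(C)C[C@@H]2C)[C@H]1C | intermediate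
26 | side-chain mono(Q) ester: 1-benzyl 3-methyl (1R,2S,3S,4S)-2-{3-methoxy-4-[(triisopropylsilyl)oxy]phenyl}-1-methyl-4-[(3E)-3-methyl-5-oxo-5-{[(4R,4aR,6R,7R,7aS)-2,4,7-trimethyloctahydro-1H-cyclopenta[c]pyridin-6-yl]oxy}pent-3-en-1-yl]cyclobutane-1,3-dicarboxylate | COc1cc([C@@H]2[C@@H](C(=O)OC)[C@H](CC/C(C)=C/C(=O)O[C@@H]3C[C@H]4[C@H](CN(C)C[C@@H]4C)[C@H]3C)[C@@]2(C)C(=O)OCc3ccccc3)ccc1O[Si](C(C)C)(C(C)C)C(C)C | intermediate
27 | triethylsilyl ester at C1 of compound 26 (benzyl replaced by triethylsilyl) | COc1cc([C@@H]2[C@@H](C(=O)OC)[C@H](CC/C(C)=C/C(=O)O[C@@H]3C[C@H]4[C@H](CN(C)C[C@@H]4C)[C@H]3C)[C@@]2(C)C(=O)O[Si](CC)(CC)CC)ccc1O[Si](C(C)C)(C(C)C)C(C)C | intermediate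
28 | C1 carboxylic acid: compound 26 with the C1 benzyl ester replaced by CO2H | COc1cc([C@@H]2[C@@H](C(=O)OC)[C@H](CC/C(C)=C/C(=O)O[C@@H]3C[C@H]4[C@H](CN(C)C[C@@H]4C)[C@H]3C)[C@@]2(C)C(=O)O)ccc1O[Si](C(C)C)(C(C)C)C(C)C | intermediate
29 | bis(Q) ester: side-chain and C1 carboxyls esterified by group Q, C3 methyl ester, aryl triisopropylsilyl ether | COc1cc([C@@H]2[C@@H](C(=O)OC)[C@H](CC/C(C)=C/C(=O)O[C@@H]3C[C@H]4[C@H](CN(C)C[C@@H]4C)[C@H]3C)[C@@]2(C)C(=O)O[C@@H]2C[C@H]3[C@H](CN(C)C[C@@H]3C)[C@H]2C)ccc1O[Si](C(C)C)(C(C)C)C(C)C | intermediate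
30 | trimethylstannyl ester at C3 of compound 29 (methyl replaced by trimethylstannyl) | COc1cc([C@@H]2[C@@H](C(=O)O[Sn](C)(C)C)[C@H](CC/C(C)=C/C(=O)O[C@@H]3C[C@H]4[C@H](CN(C)C[C@@H]4C)[C@H]3C)[C@@]2(C)C(=O)O[C@@H]2C[C@H]3[C@H](CN(C)C[C@@H]3C)[C@H]2C)ccc1O[Si](C(C)C)(C(C)C)C(C)C | intermediate
31 | C3 carboxylic acid: compound 29 with the C3 methyl ester replaced by CO2H | COc1cc([C@@H]2[C@@H](C(=O)O)[C@H](CC/C(C)=C/C(=O)O[C@@H]3C[C@H]4[C@H](CN(C)C[C@@H]4C)[C@H]3C)[C@@]2(C)C(=O)O[C@@H]2C[C@H]3[C@H](CN(C)C[C@@H]3C)[C@H]2C)ccc1O[Si](C(C)C)(C(C)C)C(C)C | intermediate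
32 | tris(Q) ester, O-triisopropylsilyl ether of the target | COc1cc([C@@H]2[C@@H](C(=O)O[C@@H]3C[C@H]4[C@H](CN(C)C[C@@H]4C)[C@H]3C)[C@H](CC/C(C)=C/C(=O)O[C@@H]3C[C@H]4[C@H](CN(C)C[C@@H]4C)[C@H]3C)[C@@]2(C)C(=O)O[C@@H]2C[C@H]3[C@H](CN(C)C[C@@H]3C)[C@H]2C)ccc1O[Si](C(C)C)(C(C)C)C(C)C | intermediate
33 | CNP0251577.2, the free phenol triester | COc1cc([C@@H]2[C@@H](C(=O)O[C@@H]3C[C@H]4[C@H](CN(C)C[C@@H]4C)[C@H]3C)[C@H](CC/C(C)=C/C(=O)O[C@@H]3C[C@H]4[C@H](CN(C)C[C@@H]4C)[C@H]3C)[C@@]2(C)C(=O)O[C@@H]2C[C@H]3[C@H](CN(C)C[C@@H]3C)[C@H]2C)ccc1O | target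

**Step count and risks**

Total step count: 21. Longest linear sequence: 13 steps (16 to 33 through steps 9 to 21).

Steps most likely to fail:

Step 7 (ring contraction). After loss of N2 the 1,4-biradical may fragment by β-scission into a cinnamate and an enoate instead of coupling, bond rotation before coupling may erode the configuration at the benzylic carbon, or the hypervalent iodine reagent may oxidise the electron-rich arene before nitrogen transfer. The fallback sets out from 12 and generates the same diazene stepwise without an arene-oxidising reagent and at lower temperature. t-BuONO in CH2Cl2 should give the N-nitroso derivative of pyrrolidine 12 F1, Zn/AcOH should reduce it to the N-amino derivative of pyrrolidine 12 F2, and HgO in benzene at rt should oxidise F2 to 1,1-diazene 13, which loses N2 and comes back to the route at 14. This fallback addresses oxidative degradation and temperature, not the intrinsic fragmentation of the biradical.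

Step 6 (C5 epimerisation). The equilibrium may not lie far enough on the side of 12, or thiyl radicals may add reversibly to the trisubstituted enoate and scramble its (E) geometry or give thiol adducts. The fallback sets out from 11 and replaces the radical hydrogen shuttle by metal-hydride hydrogen transfer. [Cp*IrI2]2 (2 mol %) in toluene at 90 °C should dehydrogenate the amine reversibly to the cyclic imine F3 and re-add the hydride until the thermodynamic epimer dominates, coming back to the route at 12 without any radical that could touch the enoate. A risk of this fallback is that F3 tautomerises to a stable enamino ester and accumulates.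

Step 18 (Mitsunobu esterification of the quaternary C1 acid). Displacement by the hindered, internally ion-paired carboxylate may stall, so that the activated alcohol eliminates to a cyclopentene and the acid is returned. The fallback switches from alcohol activation with inversion to acyl activation with retention. Setting out from 25, a Mitsunobu reaction with 4-nitrobenzoic acid (PPh3, DIAD) should give the inverted 4-nitrobenzoate F4, and K2CO3 in MeOH should release the 6R amino alcohol F5. Setting out from 28, 1-chloro-N,N,2-trimethylprop-1-en-1-amine in CH2Cl2 should give the C1 acyl chloride F6 under neutral conditions. F6 and F5 (1.5 equiv) with DMAP and pyridine at 40 °C should then give the C1 ester and come back to the route at 29.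

Further compounds
F1 | step 7 | N-nitroso derivative of pyrrolidine 12 | COc1cc([C@@H]2[C@@H](C(=O)OC)[C@H](CC/C(C)=C/C(=O)OC(C)(C)C)[C@@](N2N=O)(C)C(=O)OCc3ccccc3)ccc1O[Si](C(C)C)(C(C)C)C(C)C
F2 | step 7 | N-amino derivative of pyrrolidine 12 | COc1cc([C@@H]2[C@@H](C(=O)OC)[C@H](CC/C(C)=C/C(=O)OC(C)(C)C)[C@@](N2N)(C)C(=O)OCc3ccccc3)ccc1O[Si](C(C)C)(C(C)C)C(C)C
F3 | step 6 | 2-benzyl 4-methyl (2S,3S,4S)-3-[(3E)-5-tert-butoxy-3-methyl-5-oxopent-3-en-1-yl]-5-{3-methoxy-4-[(triisopropylsilyl)oxy]phenyl}-2-methyl-3,4-dihydro-2H-pyrrole-2,4-dicarboxylate | COc1cc(C=2[C@@H](C(=O)OC)[C@H](CC/C(C)=C/C(=O)OC(C)(C)C)[C@@](N2)(C)C(=O)OCc3ccccc3)ccc1O[Si](C(C)C)(C(C)C)C(C)C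
F4 | step 18 | (4R,4aR,6R,7R,7aS)-2,4,7-trimethyloctahydro-1H-cyclopenta[c]pyridin-6-yl 4-nitrobenzoate | O=C(O[C@@H]1C[C@H]2[C@H](CN(C)C[C@@H]2C)[C@H]1C)c1ccc(cc1)[N+](=O)[O-]
F5 | step 18 | (4R,4aR,6R,7R,7aS)-2,4,7-trimethyloctahydro-1H-cyclopenta[c]pyridin-6-ol | O[C@@H]1C[C@H]2[C@H](CN(C)C[C@@H]2C)[C@H]1C
F6 | step 18 | C1 acyl chloride of acid 28 | COc1cc([C@@H]2[C@@H](C(=O)OC)[C@H](CC/C(C)=C/C(=O)O[C@@H]3C[C@H]4[C@H](CN(C)C[C@@H]4C)[C@H]3C)[C@@]2(C)C(=O)Cl)ccc1O[Si](C(C)C)(C(C)C)C(C)C
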